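Ring C is cut at O1–C2 and C4–C4a, and also at C3–C4. This leaves three components: 2-iodo-5-methoxyresorcinol (ring A), carbon monoxide (C4), and a ring B acetophenone whose carbonyl and methyl carbons become C3 and C2. One palladium-catalysed carbonylation/carbene-insertion sequence joins them to an α-aryl enone, whose phenoxide closes ring C by oxa-Michael addition, so the complete isoflavanone forms in one flask. The step exploits the position of C4a between C5–OH and C8a–O1 of ring A. Iodine marks that carbon, and the two flanking hydroxyls are equivalent, so either closure gives the same ring. The C3 carbinol is then set by reagent-controlled enolate hydroxylation.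

Key step: step 5

Assumption: the (+)-dichlorocamphor oxaziridine is taken to give (R)-ketols from 2-substituted 1-tetralone and 3-substituted chroman-4-one enolates, so the (−)-reagent is used for (3S); the antipode, also commercial, would be used if a test run showed the opposite sense.

Abbreviations: prenyl = 3-methylbut-2-en-1-yl; TIPS = triisopropylsilyl. Isoflavanone numbering is used, with primed positions on ring B.

Step 1
Reactants: 1 2,4-dihydroxyacetophenone; 2 prenyl bromide
Product: 3 1-[2,4-dihydroxy-3-prenylphenyl]ethanone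
Conditions: KOH, H2O, 0 °C to rt
Reagents that add atoms: none
Why: Phenoxide C-alkylation (direct C-prenylation): in water the oxygens of the resacetophenone dianion are solvated, so the allylic bromide should be taken up mainly at C3, the most electron-rich carbon between the two oxygens, and the C5 and O-prenyl isomers are removed by chromatography.

Step 2
Reactants: 3 1-[2,4-dihydroxy-3-prenylphenyl]ethanone
Product: 4 1-[2-hydroxy-3-prenyl-4-(triisopropylsilyloxy)phenyl]ethanone
Conditions: TIPSCl, imidazole, DMF, 0 °C to rt
Reagents that add atoms: TIPSCl, CC(C)[Si](Cl)(C(C)C)C(C)C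
Why: Chemoselective silyl ether formation: the 2-OH is held in a hydrogen bond to the acetyl oxygen and is flanked on both sides, so only the 4-OH should be silylated, and TIPS is chosen because it withstands carbonate, phenoxide and amide bases and leaves with buffered fluoride.

Step 3
Reactants: 4 1-[2-hydroxy-3-prenyl-4-(triisopropylsilyloxy)phenyl]ethanone
Product: 5 1-[2-methoxy-3-prenyl-4-(triisopropylsilyloxy)phenyl]ethanone
Conditions: MeI, K2CO3, dry acetone, 50 °C
Reagents that add atoms: MeI, CI
Why: Williamson ether synthesis: with the 4-oxygen blocked, carbonate and excess MeI methylate the chelated 2-OH under conditions too weakly basic to enolise the ketone and free of hydroxide that could attack the hindered silyl ether.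

Step 4
Reactants: 6 5-methoxyresorcinol
Product: 7 2-iodo-5-methoxybenzene-1,3-diol
Conditions: I2, NaHCO3, H2O/THF, 0 °C
Reagents that add atoms: iodine, II
Why: Electrophilic aromatic iodination: with I2 and NaHCO3 in cold water resorcinols are iodinated at the carbon between the two hydroxyls, here C2 para to the methoxy group, and one equivalent of iodine at 0 °C holds back di-iodination.

Step 5
Reactants: 5 1-[2-methoxy-3-prenyl-4-(triisopropylsilyloxy)phenyl]ethanone; 7 2-iodo-5-methoxybenzene-1,3-diol; 8 carbon monoxide
Product: 12 rac-5-hydroxy-7-methoxy-3-[2-methoxy-3-prenyl-4-(triisopropylsilyloxy)phenyl]chroman-4-one, via tosylhydrazone 9 (not isolated), via diazoalkane 10 (not isolated), via enone 11 (not isolated)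
Conditions: TsNHNH2, 4 Å molecular sieves, dioxane, 70 °C; then 7, Pd(PPh3)4 (5 mol %), K2CO3, CO (1 atm), 90 °C
Reagents that add atoms: none
Why: Ketone 5 condenses with TsNHNH2 to 9, K2CO3 releases diazoalkane 10 slowly (Bamford–Stevens), zerovalent palladium inserts into the carbon–iodine bond of 7 and takes up CO 8 to give an aroylpalladium iodide (C4–C4a), which forms a palladium carbene with 10; acyl migration to the carbene carbon (C3–C4) and β-hydride elimination from the former methyl group release enone 11, and its phenoxide adds to the CH2 terminus (O1–C2). The closest known reaction type is the palladium-catalysed three-component coupling of aryl iodides, CO and N-tosylhydrazones to 2-substituted 1-arylprop-2-en-1-ones, followed by the known base-induced cyclisation of 2'-hydroxy-α-arylacrylophenones to isoflavanones. Ring C closes in the 6-endo-trig mode, the only one open to the phenoxide because the α-carbon of the enone is not electrophilic. C3 arises by unselective protonation of the resulting enolate, so 12 is racemic, and C3 is flattened again and set in step 7. The acylation site on ring A is secured by the iodine at the carbon between the two hydroxyls and not by ring electronics, and because these hydroxyls are equivalent no question of O-regiochemistry arises. CO uptake must outrun direct aryl–carbene coupling, which the doubly ortho-substituted arylpalladium, the CO atmosphere and the slow release of 10 favour, while the trisubstituted prenyl alkene and the TIPS ether are spectators.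

Step 6
Reactants: 12 rac-5-hydroxy-7-methoxy-3-[2-methoxy-3-prenyl-4-(triisopropylsilyloxy)phenyl]chroman-4-one
Product: 13 rac-7-methoxy-3-[2-methoxy-3-prenyl-4-(triisopropylsilyloxy)phenyl]-5-(triisopropylsilyloxy)chroman-4-one
Conditions: TIPSOTf, 2,6-lutidine, CH2Cl2, −78 to 0 °C
Reagents that add atoms: TIPSOTf, CC(C)[Si](OS(=O)(=O)C(F)(F)F)(C(C)C)C(C)C
Why: Silyl ether formation with a silyl triflate: the chelated 5-OH is the only free hydroxyl and needs the more electrophilic TIPSOTf, 2,6-lutidine is too weak and hindered a base to turn the ketone into its silyl enol ether, and the cap prevents phenoxide formation and ring A oxidation in step 7.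

Step 7
Reactants: 13 rac-7-methoxy-3-[2-methoxy-3-prenyl-4-(triisopropylsilyloxy)phenyl]-5-(triisopropylsilyloxy)chroman-4-one
Product: 15 (3S)-3-hydroxy-7-methoxy-3-[2-methoxy-3-prenyl-4-(triisopropylsilyloxy)phenyl]-5-(triisopropylsilyloxy)chroman-4-one, via sodium enolate 14 (not isolated)
Conditions: NaN(SiMe3)2, THF, −78 °C; then (−)-[(8,8-dichlorocamphoryl)sulfonyl]oxaziridine, −78 °C; AcOH quench at −78 °C
Reagents that add atoms: (−)-[(8,8-dichlorocamphoryl)sulfonyl]oxaziridine, CC1(C)[C@H]2CC[C@@]13CS(=O)(=O)N4O[C@]34C2(Cl)Cl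
Why: Davis oxidation (enolate hydroxylation with a chiral N-sulfonyloxaziridine): enolate 14 attacks the oxaziridine oxygen in an open SN2-type transition state in which the dichlorocamphor skeleton blocks one enolate face, so reagent control should set (3S) as in the hydroxylation of 2-substituted 1-tetralone and 3-substituted chroman-4-one enolates, and at −78 °C the reagent leaves the prenyl alkene untouched.

Step 8
Reactants: 15 (3S)-3-hydroxy-7-methoxy-3-[2-methoxy-3-prenyl-4-(triisopropylsilyloxy)phenyl]-5-(triisopropylsilyloxy)chroman-4-one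
Product: 16 (3S)-3,5-dihydroxy-3-[4-hydroxy-2-methoxy-3-prenylphenyl]-7-methoxychroman-4-one (target)
Conditions: Bu4NF, AcOH, THF, 0 °C
Reagents that add atoms: none
Why: Fluoride-induced desilylation: Bu4NF buffered with AcOH should cleave both aryl silyl ethers under nearly neutral conditions, which avoids acid-induced dehydration to the isoflavone, chroman formation from the ortho-prenylphenol and base-induced quinone methide formation, so C3 keeps its configuration.

Compound list
1 | 2,4-dihydroxyacetophenone | CC(=O)c1ccc(O)cc1O | starting material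
2 | prenyl bromide (1-bromo-3-methylbut-2-ene) | CC(C)=CCBr | starting material
3 | 1-[2,4-dihydroxy-3-prenylphenyl]ethanone | CC(=O)c1ccc(O)c(CC=C(C)C)c1O | intermediate
4 | 1-[2-hydroxy-3-prenyl-4-(triisopropylsilyloxy)phenyl]ethanone | CC(=O)c1ccc(O[Si](C(C)C)(C(C)C)C(C)C)c(CC=C(C)C)c1O | intermediate
5 | 1-[2-methoxy-3-prenyl-4-(triisopropylsilyloxy)phenyl]ethanone | CC(=O)c1ccc(O[Si](C(C)C)(C(C)C)C(C)C)c(CC=C(C)C)c1OC | intermediate
6 | 5-methoxyresorcinol | COc1cc(O)cc(O)c1 | starting material
7 | 2-iodo-5-methoxybenzene-1,3-diol | COc1cc(O)c(I)c(O)c1 | intermediate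
8 | carbon monoxide | [C-]#[O+] | starting material
9 | N-tosylhydrazone of 5 | CC(=NNS(=O)(=O)c1ccc(C)cc1)c1ccc(O[Si](C(C)C)(C(C)C)C(C)C)c(CC=C(C)C)c1OC | intermediate
10 | 1-diazo-1-[2-methoxy-3-prenyl-4-(triisopropylsilyloxy)phenyl]ethane | CC(=[N+]=[N-])c1ccc(O[Si](C(C)C)(C(C)C)C(C)C)c(CC=C(C)C)c1OC | intermediate
11 | 1-(2,6-dihydroxy-4-methoxyphenyl)-2-[2-methoxy-3-prenyl-4-(triisopropylsilyloxy)phenyl]prop-2-en-1-one | C=C(C(=O)c1c(O)cc(OC)cc1O)c1ccc(O[Si](C(C)C)(C(C)C)C(C)C)c(CC=C(C)C)c1OC | intermediate
12 | rac-5-hydroxy-7-methoxy-3-[2-methoxy-3-prenyl-4-(triisopropylsilyloxy)phenyl]chroman-4-one | COc1cc(O)c2c(c1)OCC(c1ccc(O[Si](C(C)C)(C(C)C)C(C)C)c(CC=C(C)C)c1OC)C2=O | intermediate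
13 | rac-7-methoxy-3-[2-methoxy-3-prenyl-4-(triisopropylsilyloxy)phenyl]-5-(triisopropylsilyloxy)chroman-4-one | COc1cc(O[Si](C(C)C)(C(C)C)C(C)C)c2c(c1)OCC(c1ccc(O[Si](C(C)C)(C(C)C)C(C)C)c(CC=C(C)C)c1OC)C2=O | intermediate
14 | sodium enolate of 13 | COc1cc(O[Si](C(C)C)(C(C)C)C(C)C)c2c(c1)OCC(c1ccc(O[Si](C(C)C)(C(C)C)C(C)C)c(CC=C(C)C)c1OC)=C2[O-].[Na+] | intermediate
15 | (3S)-3-hydroxy-7-methoxy-3-[2-methoxy-3-prenyl-4-(triisopropylsilyloxy)phenyl]-5-(triisopropylsilyloxy)chroman-4-one | COc1cc(O[Si](C(C)C)(C(C)C)C(C)C)c2c(c1)OC[C@@](O)(c1ccc(O[Si](C(C)C)(C(C)C)C(C)C)c(CC=C(C)C)c1OC)C2=O | intermediate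
16 | (3S)-3,5-dihydroxy-3-[4-hydroxy-2-methoxy-3-prenylphenyl]-7-methoxychroman-4-one | COc1cc(O)c2c(c1)OC[C@@](O)(c1ccc(O)c(CC=C(C)C)c1OC)C2=O | target

Total step count: 8. Longest linear sequence: 7 (steps 1, 2, 3, 5, 6, 7, 8).

Steps most likely to fail

Risk 1 (step 5). Three processes may interfere:
- The diazoalkane may be protonated by the free phenols before it meets palladium.
- The arylpalladium may couple with the carbene without CO uptake.
- The acylpalladium may be intercepted by phenoxide.

The fallback sets out from 5 and 7 and returns at 13, so step 6 is not needed. It replaces the carbene coupling by a polar cascade that still forms both ring C bonds in one operation.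
- Ketone 5 is converted with KN(SiMe3)2 and PhNTf2 (THF, −78 °C) into the enol triflate F1.
- Hydroxycarbonylation of F1 (Pd(OAc)2, PPh3, KOAc, CO, DMF) gives the 2-arylacrylic acid F2.
- Diol 7 is monosilylated (one equivalent of TIPSCl, imidazole) to the phenol F3.
- F3 is esterified with F2 (EDC·HCl, DMAP, CH2Cl2) to the aryl acrylate F4.
- n-BuLi (THF, −100 °C, then warming) brings about iodine–lithium exchange and an anionic Fries shift to the lithium phenoxide of the enone F5. This closes by oxa-Michael addition, and an AcOH quench gives 13.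

Risk 2 (step 7). Facial discrimination may be insufficient in the oxygen transfer to a flat, fully substituted enolate that carries an aryl group in place of the alkyl groups of the model systems. The enantiomeric purity of 15 is to be checked on a chiral HPLC phase and raised by recrystallisation if needed.

The fallback sets out from 13 and returns at 15. It sets C3 by catalytic asymmetric epoxidation.
- Enolate 14 is dehydrogenated with N-tert-butylbenzenesulfinimidoyl chloride (Mukaiyama dehydrogenation, −78 °C) to the isoflavone F6.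
- Asymmetric Weitz–Scheffer epoxidation follows, with cumene hydroperoxide, aqueous KOH, toluene and N-[4-(trifluoromethyl)benzyl]cinchoninium bromide or its cinchonidinium pseudoenantiomer, whichever a test run shows to be right. This nucleophilic oxidant ignores the prenyl alkene, and the product is the (2R,3S)-isoflavone epoxide F7.
- Ionic hydrogenation of the acetal-type C2–O bond (Et3SiH, BF3·OEt2, CH2Cl2, −78 °C) proceeds through the O1-stabilised oxocarbenium ion. The C3–O bond stays untouched, and the product is 15.

Risk 3 (step 1). O-alkylation, attack at C5 and double prenylation may compete. The fallback sets out from 1 and returns at 3.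
- Allyl bromide and K2CO3 in acetone give the 4-O-allyl ether F8, because the chelated 2-OH stays free.
- Aromatic Claisen rearrangement (N,N-diethylaniline, 200 °C) goes to C3 because of the bond fixation imposed by the chelated 2-hydroxyacetophenone unit, and gives the 3-allyl diol F9.
- Cross-metathesis with 2-methyl-2-butene (second-generation Grubbs catalyst, CH2Cl2, 40 °C) turns the allyl group into the prenyl group of 3.

Further compounds
F1 | step 5 | 1-[2-methoxy-3-prenyl-4-(triisopropylsilyloxy)phenyl]vinyl triflate | C=C(OS(=O)(=O)C(F)(F)F)c1ccc(O[Si](C(C)C)(C(C)C)C(C)C)c(CC=C(C)C)c1OC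
F2 | step 5 | 2-[2-methoxy-3-prenyl-4-(triisopropylsilyloxy)phenyl]acrylic acid | C=C(C(=O)O)c1ccc(O[Si](C(C)C)(C(C)C)C(C)C)c(CC=C(C)C)c1OC
F3 | step 5 | 2-iodo-5-methoxy-3-(triisopropylsilyloxy)phenol | COc1cc(O)c(I)c(O[Si](C(C)C)(C(C)C)C(C)C)c1
F4 | step 5 | 2-iodo-5-methoxy-3-(triisopropylsilyloxy)phenyl 2-[2-methoxy-3-prenyl-4-(triisopropylsilyloxy)phenyl]acrylate | C=C(C(=O)Oc1cc(OC)cc(O[Si](C(C)C)(C(C)C)C(C)C)c1I)c1ccc(O[Si](C(C)C)(C(C)C)C(C)C)c(CC=C(C)C)c1OC
F5 | step 5 | 1-[2-hydroxy-4-methoxy-6-(triisopropylsilyloxy)phenyl]-2-[2-methoxy-3-prenyl-4-(triisopropylsilyloxy)phenyl]prop-2-en-1-one | C=C(C(=O)c1c(O)cc(OC)cc1O[Si](C(C)C)(C(C)C)C(C)C)c1ccc(O[Si](C(C)C)(C(C)C)C(C)C)c(CC=C(C)C)c1OC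
F6 | step 7 | 7-methoxy-3-[2-methoxy-3-prenyl-4-(triisopropylsilyloxy)phenyl]-5-(triisopropylsilyloxy)chromen-4-one | COc1cc(O[Si](C(C)C)(C(C)C)C(C)C)c2c(c1)OC=C(c1ccc(O[Si](C(C)C)(C(C)C)C(C)C)c(CC=C(C)C)c1OC)C2=O
F7 | step 7 | (2R,3S)-2,3-epoxide of F6 | COc1cc(O[Si](C(C)C)(C(C)C)C(C)C)c2c(c1)O[C@@H]3O[C@]3(c4ccc(O[Si](C(C)C)(C(C)C)C(C)C)c(CC=C(C)C)c4OC)C2=O
F8 | step 1 | 1-[4-(allyloxy)-2-hydroxyphenyl]ethanone | CC(=O)c1ccc(OCC=C)cc1O
F9 | step 1 | 1-(3-allyl-2,4-dihydroxyphenyl)ethanone | CC(=O)c1ccc(O)c(CC=C)c1O
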